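A percentage point of the G charged is the unit here: cD, the concentration of D, is read in it, and each reading carries a scatter of 1 percentage point.

| setting | elm | maple | flask |
|---|---|---|---|
| G | 0.36 M | 0.36 M | 0.36 M |
| Q | 1.5 equiv | 0.75 equiv | 1.50 equiv |
| temperature | 25 °C | 31 °C | 25 °C |
| remark | the very flask that is asked about, followed so far | run made earlier |  |
| time |  |  | 4.0 d |

| run | time / h | D / % |
|---|---|---|
| elm | 15.0 | 32.5 |
| elm | 30.0 | 33.1 |
| elm | 40.0 | 34.9 |
| elm | 60.0 | 34.3 |
| elm | 72.0 | 33.9 |
| elm | 96.0 | 35.8 |
| maple | 0.500 | 0 |
| maple | 1.00 | 2.1 |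
| maple | 1.50 | 3.9 |
| maple | 2.00 | 3.8 |
| maple | 2.50 | 7.3 |
| maple | 3.00 | 6.6 |
| maple | 4.00 | 11.0 |

(each reading ± 1 percentage point)

- G is a solid; its amount is given per volume of the solution
- D taken out counts as made
- the earlier runs were read with a standard deviation of 1 percentage point
- at the start none of G is in solution
- additions bring no volume worth counting

- eta: at 4.0 d raise the temperature by 10 K, then wait 50 h
- zeta: change nothing and wait 50 h more
- theta: at 4.0 d take out 90% of the D then present, then wait 50 h
- beta: at 4.0 d add Q, 100% of the amount charged, then wait 50 h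

1. D, in percent of the G first charged, at 4.0 d
2. what to do for the largest gain in D; "none" if nothing gains more than 2 percentage points (eta / zeta / theta / beta / none)
3. D present, with what was taken out counted in, in percent of the G first charged, after eta
4. D present, with what was taken out counted in, in percent of the G first charged, after theta

Drawn from the start, the curve of D begins flat in maple, which reads 0% at 0.500 h. It then climbs, and maple gains 11 points in 3.50 h. In elm, the flask asked about, the two early readings average 32.8%. The readings from 40.0 h on scatter around the stall level, their mean of 34.7%, the plateau of the curve, with a standard error of 0.5 points. The early pair lies 1.9 points below it, against an error of 0.87 points on that gap, so the pair stays out of the mean. Replacing these later readings by the mean leaves the farthest of them 1.1 points off, against a scatter of 1 point.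

Maple's climb, run straight up to that level, meets it at a knee near 11.5 h. Maple ran at 0.75 equiv and 31 °C, so this knee is rough, but it lies earlier than elm's first reading at 15.0 h and is short against 4.0 d. The reckoning here therefore puts D at 4.0 d on the stall level.

The forecast, from the same runs, gives 34.5% for D, just under this level. It chooses beta, with 35% after eta and 57% after theta, on this ground: “I read the plateau as an equilibrium with solid G holding dissolved G constant”.

The flask stands at 34.8%. The best move is theta, gaining 20 points, while beta gains 2.8 points; eta ends at 35.1% and theta, with what was taken out counted in, at 55.0%.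

    D ⇌ Z (K = 1.20, k = 4.21 × 10⁻⁵ s⁻¹, Ea = 96.0 kJ mol⁻¹, ΔH = −10.0 kJ mol⁻¹)
    G ⇌ J, rate k2*(cs2 - [J]) while solid is left; crystals form when [J] > cs2 (solubility = 0.190 M, k = 6.74 × 10⁻⁵ s⁻¹)
    J + Q ⇌ L (K = 5.48 M⁻¹, k = 1.21 × 10⁻⁴ M⁻¹ s⁻¹, Ea = 57.0 kJ mol⁻¹, ΔH = −3.00 kJ mol⁻¹)
    J + Q ⇌ D (K = 15.0 M⁻¹, k = 2.54 × 10⁻⁴ M⁻¹ s⁻¹, Ea = 63.0 kJ mol⁻¹, ΔH = −16.0 kJ mol⁻¹)
    (constants at 25 °C)

At 96.0 h Z holds 41.7%, more than the 34.8% of D. Taking 90% of the stall level, as an estimate of what theta removes, from the theta figure leaves about 23.8% of D standing in the flask after the wait. Scaled in proportion to a Q charge of 0.900 equiv, the stall level gives 20.8%, and the neighbour flask with that charge stands higher, at 27.9%.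

The data are simulated from invented constants, noise included.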